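The retrosynthesis first traces C7–OH back to C7–F, C8–CHO to a dioxolane and 2'-OH to a MOM ether; ring C is then cut at two bonds at once, C3–C4 and O1–C8a, which leaves an (S)-aryl oxirane (ring B with C3, C2, O1) and an ortho-fluorobenzyl metal (ring A with C4).
Two features make this cut possible: O1–C2–C3 is a vicinal O,C unit whose C3 is benzylic to the 2',4'-dioxygenated ring B (an oxirane with electrophilic C3 and latent alkoxide O1), and C4–C4a–C8a is its complement (nucleophilic benzylic C4, electrophilic C8a).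
Ring A has the phloroglucinol pattern, with C5, C7 and C8a mutually meta, so the charge from attack at C8a or C7 falls on C4a, C6 and C8 and never on a donor-bearing carbon; both aryl–O bonds that flank C8 can therefore come from the two C–F bonds of symmetric 2,6-difluoro-4-methoxybenzaldehyde.
In the forward direction the ring B piece arises by two directed lithiations (prenyl, chloroacetyl) and reduction/closure to the oxirane, and the ring A piece by acetalisation, one lithiation/formylation, reduction and chlorination; the halves are joined and ring C is closed in one flask, then the groups are unmasked and C7–F is changed to C7–OH.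
The only stereocentre, C3, comes from a catalytic asymmetric transfer hydrogenation that leads to the (S)-oxirane; the SN2 opening inverts it to 3R, and no later step touches it.

Key step: step 9

Remark: isoflavan numbering is used (O1, C2, C3, C4, C4a, C5 to C8, C8a for rings C and A, primed numbers for ring B). The stereocentre of the target SMILES is read as 3R (C2 > C1' > C4 > H).

Step 1
Reactants: 1 3-methoxyphenol
Product: 2 1-methoxy-3-(methoxymethoxy)benzene
Conditions: NaH, MOMCl, DMF, 0 °C → rt
Reagents that add atoms: chloromethyl methyl ether COCCl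
Why: Williamson-type O-alkylation of the sodium phenoxide installs the MOM acetal, which survives every basic and organometallic step and later acts as the stronger ortho-directing group.

Step 2
Reactants: 2 1-methoxy-3-(methoxymethoxy)benzene
Product: 4 1-methoxy-3-(methoxymethoxy)-2-(3-methylbut-2-en-1-yl)benzene, via 2-lithio arene 3 (not isolated)
Conditions: n-BuLi, THF, 0 °C → rt; CuBr·SMe2 (10 mol %), prenyl bromide, −78 °C → rt
Reagents that add atoms: prenyl bromide CC(C)=CCBr
Why: Directed ortho-metalation should occur at the doubly coordinated and most acidic position between OMe and OMOM, and the copper-catalysed coupling of the aryllithium with prenyl bromide should take place at the primary carbon (SN2).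

Step 3
Reactants: 4 1-methoxy-3-(methoxymethoxy)-2-(3-methylbut-2-en-1-yl)benzene
Product: 6 2-chloro-1-[4-methoxy-2-(methoxymethoxy)-3-(3-methylbut-2-en-1-yl)phenyl]ethan-1-one, via aryllithium 5 (not isolated)
Conditions: n-BuLi, TMEDA, THF, −20 → 0 °C; ClCH2C(O)N(OMe)Me, −78 °C
Reagents that add atoms: 2-chloro-N-methoxy-N-methylacetamide CON(C)C(=O)CCl
Why: A second directed ortho-metalation is steered by the better-coordinating OMOM group to the one free position next to it, and the Weinreb ketone synthesis stops at the chloromethyl ketone because the chelated adduct collapses only on work-up.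

Step 4
Reactants: 6 2-chloro-1-[4-methoxy-2-(methoxymethoxy)-3-(3-methylbut-2-en-1-yl)phenyl]ethan-1-one
Product: 8 (2S)-2-[4-methoxy-2-(methoxymethoxy)-3-(3-methylbut-2-en-1-yl)phenyl]oxirane, via (S)-chlorohydrin 7 (not isolated)
Conditions: RuCl[(R,R)-TsDPEN](p-cymene) (1 mol %), HCO2H/Et3N (5:2), EtOAc, rt; then 2 M NaOH, i-PrOH, 0 °C
Reagents that add atoms: none
Why: Noyori–Ikariya asymmetric transfer hydrogenation of the aryl chloromethyl ketone sets the carbinol centre under catalyst control (the (R,R)-catalyst gives the S descriptor here because CH2Cl outranks aryl) and leaves the isolated trisubstituted alkene untouched, and the Williamson closure at CH2Cl keeps the C–O bond of the stereocentre, so the configuration is retained.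

Step 5
Reactants: 9 2,6-difluoro-4-methoxybenzaldehyde
Product: 10 2-(2,6-difluoro-4-methoxyphenyl)-1,3-dioxolane
Conditions: HOCH2CH2OH, p-TsOH·H2O (cat.), toluene, reflux, Dean–Stark
Reagents that add atoms: ethane-1,2-diol OCCO
Why: Acid-catalysed acetalisation with removal of water masks the future C8 formyl group against the organolithium and Grignard steps.

Step 6
Reactants: 10 2-(2,6-difluoro-4-methoxyphenyl)-1,3-dioxolane
Product: 12 3-(1,3-dioxolan-2-yl)-2,4-difluoro-6-methoxybenzaldehyde, via aryllithium 11 (not isolated)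
Conditions: n-BuLi, THF, −78 °C; DMF, −78 → 0 °C
Reagents that add atoms: N,N-dimethylformamide CN(C)C=O
Why: Directed ortho-metalation has no regiochemical choice because the two ring hydrogens are equivalent by symmetry and each lies between F and OMe, and the formylation with DMF brings in the carbon that becomes C4.

Step 7
Reactants: 12 3-(1,3-dioxolan-2-yl)-2,4-difluoro-6-methoxybenzaldehyde
Product: 13 [3-(1,3-dioxolan-2-yl)-2,4-difluoro-6-methoxyphenyl]methanol
Conditions: NaBH4, MeOH/THF, 0 °C
Reagents that add atoms: none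
Why: Borohydride reduction of the aldehyde is fast at 0 °C and leaves the acetal and both aryl fluorides untouched.

Step 8
Reactants: 13 [3-(1,3-dioxolan-2-yl)-2,4-difluoro-6-methoxyphenyl]methanol
Product: 14 2-[3-(chloromethyl)-2,6-difluoro-4-methoxyphenyl]-1,3-dioxolane
Conditions: PPh3, CCl4, CH2Cl2, 0 °C → rt
Reagents that add atoms: tetrachloromethane ClC(Cl)(Cl)Cl
Why: The Appel reaction converts the primary benzylic alcohol into the chloride under neutral conditions, so the acid-labile dioxolane survives.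

Step 9
Reactants: 14 2-[3-(chloromethyl)-2,6-difluoro-4-methoxyphenyl]-1,3-dioxolane; 8 (2S)-2-[4-methoxy-2-(methoxymethoxy)-3-(3-methylbut-2-en-1-yl)phenyl]oxirane
Product: 18 (3R)-8-(1,3-dioxolan-2-yl)-7-fluoro-5-methoxy-3-[4-methoxy-2-(methoxymethoxy)-3-(3-methylbut-2-en-1-yl)phenyl]-3,4-dihydro-2H-chromene, via benzylic Grignard reagent 15 (not isolated), via chloromagnesium alkoxide 16 (not isolated), via potassium alkoxide 17 (not isolated)
Conditions: 14, Mg, THF, 0 °C; then CuI (10 mol %), 8, −40 → 0 °C; then KOt-Bu, DMPU, 60 °C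
Reagents that add atoms: none
Why: Copper-catalysed SN2 attack of the benzylic Grignard carbon C4 of 15 on the benzylic oxirane carbon C3 of 8 makes the C4–C3 bond and releases O1 as an alkoxide (16), which after exchange of magnesium for potassium (17) adds to C8a and expels fluoride (SNAr), so that the two halves are joined and ring C is closed in one flask as a formal anionic [3+3] annulation. The closest known reaction types are the invertive opening of electron-rich aryl oxiranes at the benzylic carbon by allyl-, vinyl-, aryl- and benzyl-type Grignard reagents and the alkoxide cyclisation of 3-(2-fluoroaryl)propan-1-ols to chromans. Ring C closes by a six-membered ipso attack of O1 on C8a (6-exo-trig, the charge being pushed out of the new ring onto C8 and C6). C3 is the only stereocentre and is controlled by the substrate alone: backside attack inverts the (S)-oxirane carbon and gives 3R. The step needs attack at C3 rather than C2, which the para-methoxy and ortho-OMOM donors of ring B should secure (weakened benzylic C–O bond, magnesium held between the oxirane and MOM oxygens), and it needs C–C bond formation to outrun a hydride shift of the oxirane, for which low temperature, the chloride counter-ion and copper catalysis are chosen. Of the two fluorides only the one at C8a lies within reach of O1, both ortho positions of the benzyl metal are blocked against ortho attack, and C5–OMe and C7–F are meta to C8a, so they assist the fluoride displacement inductively instead of opposing it.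

Step 10
Reactants: 18 (3R)-8-(1,3-dioxolan-2-yl)-7-fluoro-5-methoxy-3-[4-methoxy-2-(methoxymethoxy)-3-(3-methylbut-2-en-1-yl)phenyl]-3,4-dihydro-2H-chromene
Product: 19 (3R)-7-fluoro-3-[2-hydroxy-4-methoxy-3-(3-methylbut-2-en-1-yl)phenyl]-5-methoxy-3,4-dihydro-2H-chromene-8-carbaldehyde
Conditions: 3 M aq HCl, THF, 45 °C
Reagents that add atoms: water O
Why: Acid hydrolysis cleaves both acetals, the dioxolane easily because its oxocarbenium ion is stabilised by the para C5 methoxy group and the ortho O1, and the aryl MOM ether under the same conditions, while C3 has no pathway to epimerise.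

Step 11
Reactants: 19 (3R)-7-fluoro-3-[2-hydroxy-4-methoxy-3-(3-methylbut-2-en-1-yl)phenyl]-5-methoxy-3,4-dihydro-2H-chromene-8-carbaldehyde
Product: 21 (3R)-7-hydroxy-3-[2-hydroxy-4-methoxy-3-(3-methylbut-2-en-1-yl)phenyl]-5-methoxy-3,4-dihydro-2H-chromene-8-carbaldehyde, via 2-(methylsulfonyl)ethyl aryl ether 20 (not isolated)
Conditions: MeSO2CH2CH2OH, NaH, DMF, 0 → 40 °C; then dilute HCl
Reagents that add atoms: 2-(methylsulfonyl)ethanol CS(=O)(=O)CCO
Why: The unmasked C8 formyl group, ortho to C7, activates the remaining fluoride for SNAr by the alkoxide of 2-(methylsulfonyl)ethanol, and the ether formed loses methyl vinyl sulfone by E1cB elimination, so the reagent serves as a mild hydroxide equivalent.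

Compound list
1 | 3-methoxyphenol | COc1cccc(O)c1 | starting material
2 | 1-methoxy-3-(methoxymethoxy)benzene | COc1cccc(OCOC)c1 | intermediate
3 | [2-methoxy-6-(methoxymethoxy)phenyl]lithium | COc1cccc(OCOC)c1[Li] | intermediate
4 | 1-methoxy-3-(methoxymethoxy)-2-(3-methylbut-2-en-1-yl)benzene | COc1cccc(OCOC)c1CC=C(C)C | intermediate
5 | [4-methoxy-2-(methoxymethoxy)-3-(3-methylbut-2-en-1-yl)phenyl]lithium | COc1ccc([Li])c(OCOC)c1CC=C(C)C | intermediate
6 | 2-chloro-1-[4-methoxy-2-(methoxymethoxy)-3-(3-methylbut-2-en-1-yl)phenyl]ethan-1-one | COc1ccc(C(=O)CCl)c(OCOC)c1CC=C(C)C | intermediate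
7 | (1S)-2-chloro-1-[4-methoxy-2-(methoxymethoxy)-3-(3-methylbut-2-en-1-yl)phenyl]ethan-1-ol | COc1ccc([C@H](O)CCl)c(OCOC)c1CC=C(C)C | intermediate
8 | (2S)-2-[4-methoxy-2-(methoxymethoxy)-3-(3-methylbut-2-en-1-yl)phenyl]oxirane | COc1ccc([C@H]2CO2)c(OCOC)c1CC=C(C)C | intermediate
9 | 2,6-difluoro-4-methoxybenzaldehyde | O=Cc1c(F)cc(OC)cc1F | starting material
10 | 2-(2,6-difluoro-4-methoxyphenyl)-1,3-dioxolane | COc1cc(F)c(C2OCCO2)c(F)c1 | intermediate
11 | [3-(1,3-dioxolan-2-yl)-2,4-difluoro-6-methoxyphenyl]lithium | COc1cc(F)c(C2OCCO2)c(F)c1[Li] | intermediate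
12 | 3-(1,3-dioxolan-2-yl)-2,4-difluoro-6-methoxybenzaldehyde | COc1cc(F)c(C2OCCO2)c(F)c1C=O | intermediate
13 | [3-(1,3-dioxolan-2-yl)-2,4-difluoro-6-methoxyphenyl]methanol | COc1cc(F)c(C2OCCO2)c(F)c1CO | intermediate
14 | 2-[3-(chloromethyl)-2,6-difluoro-4-methoxyphenyl]-1,3-dioxolane | COc1cc(F)c(C2OCCO2)c(F)c1CCl | intermediate
15 | {[3-(1,3-dioxolan-2-yl)-2,4-difluoro-6-methoxyphenyl]methyl}magnesium chloride | COc1cc(F)c(C2OCCO2)c(F)c1C[Mg]Cl | intermediate
16 | chloromagnesium (2R)-3-[3-(1,3-dioxolan-2-yl)-2,4-difluoro-6-methoxyphenyl]-2-[4-methoxy-2-(methoxymethoxy)-3-(3-methylbut-2-en-1-yl)phenyl]propan-1-olate | COc1ccc([C@H](CO[Mg]Cl)Cc2c(F)c(C3OCCO3)c(F)cc2OC)c(OCOC)c1CC=C(C)C | intermediate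
17 | potassium (2R)-3-[3-(1,3-dioxolan-2-yl)-2,4-difluoro-6-methoxyphenyl]-2-[4-methoxy-2-(methoxymethoxy)-3-(3-methylbut-2-en-1-yl)phenyl]propan-1-olate | COc1ccc([C@H](C[O-])Cc2c(F)c(C3OCCO3)c(F)cc2OC)c(OCOC)c1CC=C(C)C.[K+] | intermediate
18 | (3R)-8-(1,3-dioxolan-2-yl)-7-fluoro-5-methoxy-3-[4-methoxy-2-(methoxymethoxy)-3-(3-methylbut-2-en-1-yl)phenyl]-3,4-dihydro-2H-chromene | COc1ccc([C@@H]2COc3c(C4OCCO4)c(F)cc(OC)c3C2)c(OCOC)c1CC=C(C)C | intermediate
19 | (3R)-7-fluoro-3-[2-hydroxy-4-methoxy-3-(3-methylbut-2-en-1-yl)phenyl]-5-methoxy-3,4-dihydro-2H-chromene-8-carbaldehyde | COc1ccc([C@@H]2COc3c(C=O)c(F)cc(OC)c3C2)c(O)c1CC=C(C)C | intermediate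
20 | (3R)-3-[2-hydroxy-4-methoxy-3-(3-methylbut-2-en-1-yl)phenyl]-5-methoxy-7-[2-(methylsulfonyl)ethoxy]-3,4-dihydro-2H-chromene-8-carbaldehyde | COc1ccc([C@@H]2COc3c(C=O)c(OCCS(C)(=O)=O)cc(OC)c3C2)c(O)c1CC=C(C)C | intermediate
21 | (3R)-7-hydroxy-3-[2-hydroxy-4-methoxy-3-(3-methylbut-2-en-1-yl)phenyl]-5-methoxy-3,4-dihydro-2H-chromene-8-carbaldehyde | COc1ccc([C@@H]2COc3c(C=O)c(O)cc(OC)c3C2)c(O)c1CC=C(C)C | target

Total step count: 11. Longest linear sequence: 7 steps (steps 1 to 4 or 5 to 8, then 9 to 11).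

Steps most likely to fail

Step 9. Several processes could spoil the step:
- attack at the unsubstituted oxirane carbon;
- a hydride shift of the oxirane, induced by magnesium salts, before the C–C bond forms;
- partial ionisation at C3 with erosion of enantiopurity;
- a sluggish fluoride displacement.

The fallback sets out from 8 and 14 and returns at 18. It makes the two bonds one after the other and sets C3 with an auxiliary (Evans alkylation).
- InCl3-catalysed Meinwald rearrangement of 8 (THF, rt) should give 2-[4-methoxy-2-(methoxymethoxy)-3-(3-methylbut-2-en-1-yl)phenyl]acetaldehyde F1.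
- Pinnick oxidation (NaClO2, NaH2PO4, 2-methylbut-2-ene, t-BuOH/H2O) should give [4-methoxy-2-(methoxymethoxy)-3-(3-methylbut-2-en-1-yl)phenyl]acetic acid F2.
- Acylation of (4R)-4-benzyl-1,3-oxazolidin-2-one (pivaloyl chloride, Et3N, LiCl, THF) should give (4R)-4-benzyl-3-{[4-methoxy-2-(methoxymethoxy)-3-(3-methylbut-2-en-1-yl)phenyl]acetyl}-1,3-oxazolidin-2-one F3.
- Enolisation with NaN(SiMe3)2 (THF, −78 °C) and alkylation by 14 (NaI) on the enolate face remote from the benzyl group should give (4R)-4-benzyl-3-{(2R)-3-[3-(1,3-dioxolan-2-yl)-2,4-difluoro-6-methoxyphenyl]-2-[4-methoxy-2-(methoxymethoxy)-3-(3-methylbut-2-en-1-yl)phenyl]propanoyl}-1,3-oxazolidin-2-one F4.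
- LiBH4 (Et2O, H2O, 0 °C) should release (2R)-3-[3-(1,3-dioxolan-2-yl)-2,4-difluoro-6-methoxyphenyl]-2-[4-methoxy-2-(methoxymethoxy)-3-(3-methylbut-2-en-1-yl)phenyl]propan-1-ol F5.
- KOt-Bu (THF/DMPU, 60 °C) closes ring C to 18.

Step 3. The doubly activated benzylic–allylic CH2 of the prenyl chain may be deprotonated in competition, or metalation may occur next to OMe instead of OMOM.

The fallback sets out from 1 and returns at 6. It puts the ketone carbon in place first and uses no alkyllithium once the prenyl group is present.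
- Friedel–Crafts acylation of 1 (AcOH, BF3·OEt2, 90 °C) should give 1-(2-hydroxy-4-methoxyphenyl)ethan-1-one F6.
- Ortho C-alkylation of its sodium phenoxide in an apolar medium (NaH, toluene, prenyl bromide) should give 1-[2-hydroxy-4-methoxy-3-(3-methylbut-2-en-1-yl)phenyl]ethan-1-one F7.
- MOMCl and NaH (DMF) should give 1-[4-methoxy-2-(methoxymethoxy)-3-(3-methylbut-2-en-1-yl)phenyl]ethan-1-one F8.
- Chlorination of the kinetic enolate (LiN(SiMe3)2, THF, −78 °C; N-chlorosuccinimide) leads to 6.

Step 10. While the MOM group is cleaved in protic acid, the liberated 2'-phenol may add to the prenyl double bond under acid catalysis and close a dimethylchroman ring.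

The fallback sets out from 18 and returns at 21. It changes the order of the end game so that the free ortho-prenylphenol never meets protic acid.
- Selective acetal exchange (pyridinium p-toluenesulfonate, acetone/H2O, rt) should give (3R)-7-fluoro-5-methoxy-3-[4-methoxy-2-(methoxymethoxy)-3-(3-methylbut-2-en-1-yl)phenyl]-3,4-dihydro-2H-chromene-8-carbaldehyde F9.
- 2-(Methylsulfonyl)ethanol and NaH (DMF) should pass through (3R)-5-methoxy-3-[4-methoxy-2-(methoxymethoxy)-3-(3-methylbut-2-en-1-yl)phenyl]-7-[2-(methylsulfonyl)ethoxy]-3,4-dihydro-2H-chromene-8-carbaldehyde F10.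
- The same flask should then deliver (3R)-7-hydroxy-5-methoxy-3-[4-methoxy-2-(methoxymethoxy)-3-(3-methylbut-2-en-1-yl)phenyl]-3,4-dihydro-2H-chromene-8-carbaldehyde F11.
- The MOM ether is removed last under aprotic conditions (TMSOTf, 2,2'-bipyridyl, CH2Cl2, 0 °C; then H2O) to give 21.

Further compounds
F1 | step 9 | 2-[4-methoxy-2-(methoxymethoxy)-3-(3-methylbut-2-en-1-yl)phenyl]acetaldehyde | COc1ccc(CC=O)c(OCOC)c1CC=C(C)C
F2 | step 9 | [4-methoxy-2-(methoxymethoxy)-3-(3-methylbut-2-en-1-yl)phenyl]acetic acid | COc1ccc(CC(=O)O)c(OCOC)c1CC=C(C)C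
F3 | step 9 | (4R)-4-benzyl-3-{[4-methoxy-2-(methoxymethoxy)-3-(3-methylbut-2-en-1-yl)phenyl]acetyl}-1,3-oxazolidin-2-one | COc1ccc(CC(=O)N2[C@H](Cc3ccccc3)COC2=O)c(OCOC)c1CC=C(C)C
F4 | step 9 | (4R)-4-benzyl-3-{(2R)-3-[3-(1,3-dioxolan-2-yl)-2,4-difluoro-6-methoxyphenyl]-2-[4-methoxy-2-(methoxymethoxy)-3-(3-methylbut-2-en-1-yl)phenyl]propanoyl}-1,3-oxazolidin-2-one | COc1ccc([C@H](C(=O)N2[C@H](Cc3ccccc3)COC2=O)Cc2c(F)c(C3OCCO3)c(F)cc2OC)c(OCOC)c1CC=C(C)C
F5 | step 9 | (2R)-3-[3-(1,3-dioxolan-2-yl)-2,4-difluoro-6-methoxyphenyl]-2-[4-methoxy-2-(methoxymethoxy)-3-(3-methylbut-2-en-1-yl)phenyl]propan-1-ol | COc1ccc([C@H](CO)Cc2c(F)c(C3OCCO3)c(F)cc2OC)c(OCOC)c1CC=C(C)C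
F6 | step 3 | 1-(2-hydroxy-4-methoxyphenyl)ethan-1-one | CC(=O)c1ccc(OC)cc1O
F7 | step 3 | 1-[2-hydroxy-4-methoxy-3-(3-methylbut-2-en-1-yl)phenyl]ethan-1-one | CC(=O)c1ccc(OC)c(CC=C(C)C)c1O
F8 | step 3 | 1-[4-methoxy-2-(methoxymethoxy)-3-(3-methylbut-2-en-1-yl)phenyl]ethan-1-one | CC(=O)c1ccc(OC)c(CC=C(C)C)c1OCOC
F9 | step 10 | (3R)-7-fluoro-5-methoxy-3-[4-methoxy-2-(methoxymethoxy)-3-(3-methylbut-2-en-1-yl)phenyl]-3,4-dihydro-2H-chromene-8-carbaldehyde | COc1ccc([C@@H]2COc3c(C=O)c(F)cc(OC)c3C2)c(OCOC)c1CC=C(C)C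
F10 | step 10 | (3R)-5-methoxy-3-[4-methoxy-2-(methoxymethoxy)-3-(3-methylbut-2-en-1-yl)phenyl]-7-[2-(methylsulfonyl)ethoxy]-3,4-dihydro-2H-chromene-8-carbaldehyde | COc1ccc([C@@H]2COc3c(C=O)c(OCCS(C)(=O)=O)cc(OC)c3C2)c(OCOC)c1CC=C(C)C
F11 | step 10 | (3R)-7-hydroxy-5-methoxy-3-[4-methoxy-2-(methoxymethoxy)-3-(3-methylbut-2-en-1-yl)phenyl]-3,4-dihydro-2H-chromene-8-carbaldehyde | COc1ccc([C@@H]2COc3c(C=O)c(O)cc(OC)c3C2)c(OCOC)c1CC=C(C)C
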